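**Retrosynthetic overview**

1. The target is the C8 angelate of an 8,10-anti diol, which comes from a β-hydroxy ketone (C8=O, C10–OH) and this from a 2-isoxazoline that bridges C8 and C10 of the ten-membered ring. The C8(O)–C9H2–C10(OH)(CH3) segment of that ring is the retron of a nitrile oxide/1,1-disubstituted alkene (3+2) adduct.
2. Key disconnection: the C8–C9 bond (with O–C10), by cycloaddition of a C8 nitrile oxide carried on the γ-lactone onto the terminal C9=C10 alkene. The cis C6/C7 fusion of the lactone and the Z C4=C5 alkene fold the C7→C1 tether; a BnMe2Si group on C1 blocks the competing C1=C2 alkene.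
3. C3–C4 and the C3 stereocentre: carbonylative Sonogashira coupling of a Z vinyl iodide with 2-methylbut-1-en-3-yne, CBS reduction, then trans-hydrosilylation (E C1=C2 after later protodesilylation).
4. C6–C7 and the α-methylene-γ-lactone: catalytic asymmetric chromium-mediated 2-(alkoxycarbonyl)allylation of (Z)-3-iodobut-2-enal with a Baylis–Hillman-derived allylic bromide.
5. Ring order: γ-lactone (step 5), then the ten-membered carbocycle together with a temporary isoxazoline ring (step 13), isoxazoline opened (step 15).

Key step: step 13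

Remark (numbering used throughout): C13H2=C11, C12 (lactone C=O), C6 (lactone O–CH), C5=C4(CH3), C3 (OAc), C2=C1, C10 (C(OH)CH3), C9 (CH2), C8 (CH–O-angelate), C7. The SMILES is read as 3R,6R,7S,8R,10R with H6 and H7 on the same face (cis-fused lactone), 4Z and 1E.

Remark (assumption): in step 5 the (S,S) antipode of the ligand is assumed to direct the allyl group to the Si face of the aldehyde; if the sense is the opposite, the (R,R) ligand is used.

**Route**

Step 1
Reactants: 1 but-2-yn-1-ol
Product: 3 (Z)-3-iodobut-2-en-1-ol, via cyclic alkenylalanate 2 (not isolated)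
Conditions: NaAlH2(OCH2CH2OMe)2 (Red-Al), THF, 0 °C → rt; then I2, THF, −78 → 0 °C
Reagents that add atoms: iodine, II
Why: trans-hydroalumination of the propargylic alcohol puts hydride on C2 and aluminium on C3 inside a five-membered alkoxyalanate, and iodinolysis with retention should give the Z iodide.

Step 2
Reactants: 3 (Z)-3-iodobut-2-en-1-ol
Product: 4 (Z)-3-iodobut-2-enal
Conditions: MnO2, CH2Cl2, rt; used at once
Reagents that add atoms: none
Why: neutral allylic oxidation with MnO2 should keep the Z geometry of the β-iodo enal.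

Step 3
Reactants: 5 methyl acrylate; 6 (tert-butyldimethylsilyloxy)acetaldehyde
Product: 7 methyl 4-(tert-butyldimethylsilyloxy)-3-hydroxy-2-methylidenebutanoate (racemic)
Conditions: DABCO (0.5 equiv), dioxane/H2O, rt
Reagents that add atoms: none
Why: Morita–Baylis–Hillman reaction of an unhindered α-silyloxy aldehyde with an acrylate; the stereocentre is removed in step 4.

Step 4
Reactants: 7 the Baylis–Hillman alcohol
Product: 8 methyl (Z)-2-(bromomethyl)-4-(tert-butyldimethylsilyloxy)but-2-enoate
Conditions: NBS, Me2S, CH2Cl2, 0 °C → rt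
Reagents that add atoms: N-bromosuccinimide, O=C1CCC(=O)N1Br
Why: Corey–Kim-type activation followed by SN2′ bromide attack should give the transposed, thermodynamically preferred Z allylic bromide (substituent trans to the ester).

Step 5
Reactants: 4 (Z)-3-iodobut-2-enal; 8 the allylic bromide
Product: 11 (4S,5S)-4-[(tert-butyldimethylsilyloxy)methyl]-5-[(Z)-2-iodoprop-1-enyl]-3-methylideneoxolan-2-one (cis-lactone), via O-trimethylsilyl ether 9 (not isolated), via syn-hydroxy ester 10 (not isolated)
Conditions: CrCl2 (10 mol%), (S,S)-3,6-di-tert-butyl-1,8-bis(4-isopropyl-4,5-dihydrooxazol-2-yl)carbazole (12 mol%), Mn powder, TMSCl, THF, rt; then citric acid, MeOH, rt; PPTS, CH2Cl2, rt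
Reagents that add atoms: none
Why: catalytic asymmetric Nozaki–Hiyama-type 2-(alkoxycarbonyl)allylation, in which the γ-substituted allylchromium adds at its γ-carbon through a chair transition state to give the syn adduct (hence the cis lactone after acid-induced lactonisation) while the chiral tridentate ligand on chromium selects the Si face of the aldehyde, setting C6 and C7.

Step 6
Reactants: 11 the lactone vinyl iodide; 12 2-methylbut-1-en-3-yne
Product: 13 the enynone, 11 with iodine replaced by a 4-methylpent-4-en-2-ynoyl group (side chain (1Z)-2,6-dimethyl-3-oxohepta-1,6-dien-4-yn-1-yl)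
Conditions: PdCl2(PPh3)2 (5 mol%), CuI (2 mol%), CO (1 atm), Et3N, THF, rt
Reagents that add atoms: carbon monoxide, [C-]#[O+]
Why: carbonylative Sonogashira coupling, in which oxidative addition to the vinyl iodide with retention, CO insertion and alkynyl transfer should give the alkynyl ketone with the Z C4=C5 geometry intact.

Step 7
Reactants: 13 the enynone
Product: 14 the propargylic alcohol (side chain (1Z,3S)-3-hydroxy-2,6-dimethylhepta-1,6-dien-4-yn-1-yl; lactone centres as in 11)
Conditions: (S)-2-methyl-CBS-oxazaborolidine (20 mol%), catecholborane, CH2Cl2, −78 °C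
Reagents that add atoms: none
Why: Corey–Bakshi–Shibata reduction with the alkynyl group as the small and the α-methylalkenyl group as the large substituent, so the (S)-catalyst should deliver hydride to give the C3 configuration of the target (formally S here because the alkyne outranks the alkene).

Step 8
Reactants: 14 the propargylic alcohol
Product: 15 the dienylsilane (side chain (1Z,3R,4Z)-5-[benzyl(dimethyl)silyl]-3-hydroxy-2,6-dimethylhepta-1,4,6-trien-1-yl)
Conditions: [Cp*Ru(MeCN)3]PF6 (5 mol%), BnMe2SiH, CH2Cl2, 0 °C
Reagents that add atoms: benzyldimethylsilane, C[SiH](C)Cc1ccccc1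
Why: ruthenium-catalysed trans-hydrosilylation of a propargylic alcohol adds H to C2 and silicon to the distal C1 in anti fashion, which fixes C3 and C10 trans across C1=C2 and places the bulky silyl group on C1.

Step 9
Reactants: 15 the dienylsilane alcohol
Product: 16 the C3 acetate of 15
Conditions: Ac2O, pyridine, DMAP (cat.), CH2Cl2, 0 °C → rt
Reagents that add atoms: acetic anhydride, CC(=O)OC(C)=O
Why: standard acylation of the only free hydroxyl installs the acetate of the target without touching C3.

Step 10
Reactants: 16 the acetate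
Product: 17 the primary C8 alcohol (16 without the silyl ether)
Conditions: CSA (10 mol%), MeOH/CH2Cl2, 0 °C
Reagents that add atoms: none
Why: acid-catalysed methanolysis cleaves the primary silyl ether selectively and leaves the acetate and the vinylsilane in place.

Step 11
Reactants: 17 the primary alcohol
Product: 18 the C8 aldehyde
Conditions: Dess–Martin periodinane, CH2Cl2, 0 °C; used at once
Reagents that add atoms: none
Why: Dess–Martin oxidation under non-basic conditions should give the aldehyde without epimerising C7 or moving the exocyclic alkene.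

Step 12
Reactants: 18 the aldehyde
Product: 19 the C8 aldoxime (E/Z mixture, both usable)
Conditions: NH2OH·HCl (1.1 equiv), NaOAc, MeOH, 0 °C
Reagents that add atoms: hydroxylamine (as its hydrochloride), NO
Why: oxime condensation at a buffered, weakly acidic pH is much faster than conjugate addition of hydroxylamine to the α-methylene lactone.

Step 13
Reactants: 19 the aldoxime
Product: 22 the C1-silylated 3,5-bridged 2-isoxazoline of the ten-membered ring, via hydroximoyl chloride 20 (not isolated), via nitrile oxide 21 (not isolated)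
Conditions: NCS, pyridine (cat.), CHCl3, rt; then addition by syringe pump to Et3N in CH2Cl2 (0.5 mM final), rt
Reagents that add atoms: none
Why: Et3N dehydrochlorinates the hydroximoyl chloride to the nitrile oxide, which adds in a concerted (3+2) cycloaddition across the terminal C9=C10 alkene, C8 bonding to the CH2 terminus C9 and O to the methyl-bearing C10, the orientation generally found with 1,1-disubstituted alkenes. The closest known reaction type is the macrocyclic intramolecular nitrile oxide cycloaddition that gives 3,5-bridged 2-isoxazolines; the carbocycle closes in the ten-membered endo (bridged) mode and the five-membered isoxazoline forms at the same time as the two-atom bridge of a bicyclo[7.2.1] system. The new stereocentre C10 is controlled by C7 and the cis-fused lactone: with the lactone carbon C11 anti to the forming C8–C9 bond and H7 turned towards the alkene, C6 and the C5=C4–C3–C2=C1 tether lie on one flank of the dipole only, so C1 can reach C10 from that side alone and O should add to the face that gives 10R. The step needs site selectivity for C9=C10 over C1=C2, whose seven-membered fused closure would otherwise be the easier one, and the BnMe2Si group on C1 secures it by making that alkene trisubstituted and blocking O–C1 bonding. The trisubstituted C4=C5 and the exocyclic C11=C13 alkenes cannot be reached within the molecule, and furoxan formation and intermolecular addition to the α-methylene lactone are held back by slow generation at high dilution.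

Step 14
Reactants: 22 the silylated isoxazoline
Product: 23 the bridged isoxazoline with the E C1=C2 alkene
Conditions: AgF, THF/MeOH/H2O, rt, dark
Reagents that add atoms: none
Why: fluoride-assisted silicon-to-silver exchange and protonation (protodesilylation) replace silicon by hydrogen with retention, which should give the E alkene under non-basic conditions.

Step 15
Reactants: 23 the isoxazoline
Product: 25 the β-hydroxy ketone (C8=O, C10–OH), via β-hydroxy imine 24 (not isolated)
Conditions: Mo(CO)6, B(OH)3, MeCN/H2O (8:1), 75 °C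
Reagents that add atoms: water, O
Why: reductive N–O cleavage by Mo(CO)6 and hydrolysis of the imine unveil the aldol-type unit without touching C10, while boric acid traps the ammonia that could otherwise add to the α-methylene lactone or move the exocyclic alkene.

Step 16
Reactants: 25 the β-hydroxy ketone
Product: 26 the 8,10-anti diol (8R,10R)
Conditions: Me4NBH(OAc)3, MeCN/AcOH (1:1), −30 °C
Reagents that add atoms: none
Why: Evans–Saksena reduction, in which the tertiary C10 hydroxyl exchanges onto boron and delivers hydride through a six-membered chair, should give the 1,3-anti diol and thus 8R, with esters and the enoate untouched.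

Step 17
Reactants: 26 the diol; 27 angelic acid
Product: 29 the target, (3R,6R,7S,8R,10R)-3-acetoxy-8-angeloyloxy-10-hydroxygermacra-1(E),4(Z),11(13)-trien-6,12-olide in the numbering above, via mixed anhydride 28 (not isolated)
Conditions: 27, 2,4,6-trichlorobenzoyl chloride, Et3N, toluene, rt; then 26, toluene, 75 °C
Reagents that add atoms: none
Why: Yamaguchi-type mixed-anhydride esterification without DMAP should acylate the secondary C8 hydroxyl in preference to the tertiary C10 hydroxyl and avoid angelate-to-tiglate isomerisation.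

**Compound list**

1 | but-2-yn-1-ol | CC#CCO | starting material
2 | sodium cyclic (Z)-alkenylalanate from 1 (formed in the flask, not isolated) | CC1=CCO[Al-]1(OCCOC)OCCOC.[Na+] | intermediate
3 | (Z)-3-iodobut-2-en-1-ol | C/C(I)=C/CO | intermediate
4 | (Z)-3-iodobut-2-enal | C/C(I)=C/C=O | intermediate
5 | methyl acrylate | C=CC(=O)OC | starting material
6 | (tert-butyldimethylsilyloxy)acetaldehyde | O=CCO[Si](C)(C)C(C)(C)C | starting material
7 | methyl 4-(tert-butyldimethylsilyloxy)-3-hydroxy-2-methylidenebutanoate (racemic) | C=C(C(=O)OC)C(O)CO[Si](C)(C)C(C)(C)C | intermediate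
8 | methyl (Z)-2-(bromomethyl)-4-(tert-butyldimethylsilyloxy)but-2-enoate | COC(=O)/C(CBr)=C/CO[Si](C)(C)C(C)(C)C | intermediate
9 | O-trimethylsilyl ether of 10 (formed in the flask, not isolated) | C=C(C(=O)OC)[C@@H](CO[Si](C)(C)C(C)(C)C)[C@H](O[Si](C)(C)C)/C=C(/C)I | intermediate
10 | methyl (5Z)-4-hydroxy-6-iodo-2-methylidene-3-[(tert-butyldimethylsilyloxy)methyl]hept-5-enoate, 3,4-syn (formed in the flask, not isolated) | C=C(C(=O)OC)[C@@H](CO[Si](C)(C)C(C)(C)C)[C@H](O)/C=C(/C)I | intermediate
11 | (4S,5S)-4-[(tert-butyldimethylsilyloxy)methyl]-5-[(Z)-2-iodoprop-1-enyl]-3-methylideneoxolan-2-one | C=C1C(=O)O[C@H](/C=C(/C)I)[C@@H]1CO[Si](C)(C)C(C)(C)C | intermediate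
12 | 2-methylbut-1-en-3-yne | C=C(C)C#C | starting material
13 | enynone: lactone of 11 carrying (1Z)-2,6-dimethyl-3-oxohepta-1,6-dien-4-yn-1-yl at C6 | C=C1C(=O)O[C@H](/C=C(/C)C(=O)C#CC(C)=C)[C@@H]1CO[Si](C)(C)C(C)(C)C | intermediate
14 | propargylic alcohol: side chain (1Z,3S)-3-hydroxy-2,6-dimethylhepta-1,6-dien-4-yn-1-yl | C=C1C(=O)O[C@H](/C=C(/C)[C@H](O)C#CC(C)=C)[C@@H]1CO[Si](C)(C)C(C)(C)C | intermediate
15 | dienylsilane alcohol: side chain (1Z,3R,4Z)-5-[benzyl(dimethyl)silyl]-3-hydroxy-2,6-dimethylhepta-1,4,6-trien-1-yl | C=C1C(=O)O[C@H](/C=C(/C)[C@H](O)/C=C(\[Si](C)(C)Cc2ccccc2)C(C)=C)[C@@H]1CO[Si](C)(C)C(C)(C)C | intermediate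
16 | C3 acetate of 15 | C=C1C(=O)O[C@H](/C=C(/C)[C@H](OC(C)=O)/C=C(\[Si](C)(C)Cc2ccccc2)C(C)=C)[C@@H]1CO[Si](C)(C)C(C)(C)C | intermediate
17 | primary C8 alcohol | C=C1C(=O)O[C@H](/C=C(/C)[C@H](OC(C)=O)/C=C(\[Si](C)(C)Cc2ccccc2)C(C)=C)[C@@H]1CO | intermediate
18 | C8 aldehyde | C=C1C(=O)O[C@H](/C=C(/C)[C@H](OC(C)=O)/C=C(\[Si](C)(C)Cc2ccccc2)C(C)=C)[C@@H]1C=O | intermediate
19 | C8 aldoxime | C=C1C(=O)O[C@H](/C=C(/C)[C@H](OC(C)=O)/C=C(\[Si](C)(C)Cc2ccccc2)C(C)=C)[C@@H]1C=NO | intermediate
20 | C8 hydroximoyl chloride (formed in the flask, not isolated) | C=C1C(=O)O[C@H](/C=C(/C)[C@H](OC(C)=O)/C=C(\[Si](C)(C)Cc2ccccc2)C(C)=C)[C@@H]1C(Cl)=NO | intermediate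
21 | C8 nitrile oxide (formed in the flask, not isolated) | C=C1C(=O)O[C@H](/C=C(/C)[C@H](OC(C)=O)/C=C(\[Si](C)(C)Cc2ccccc2)C(C)=C)[C@@H]1C#[N+][O-] | intermediate
22 | C1-silylated bridged isoxazoline (ten-membered carbocycle, O–N bridge from C10 to C8) | C=C1C(=O)O[C@@H]2/C=C(/C)[C@H](OC(C)=O)/C=C(\[Si](C)(C)Cc4ccccc4)[C@]3(C)ON=C(C3)[C@H]12 | intermediate
23 | bridged isoxazoline with E C1=C2 | C=C1C(=O)O[C@@H]2/C=C(/C)[C@H](OC(C)=O)/C=C/[C@]3(C)ON=C(C3)[C@H]12 | intermediate
24 | β-hydroxy imine (formed in the flask, not isolated) | C=C1C(=O)O[C@@H]2/C=C(/C)[C@H](OC(C)=O)/C=C/[C@](C)(O)CC(=N)[C@H]12 | intermediate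
25 | β-hydroxy ketone (C8=O, 10R-OH) | C=C1C(=O)O[C@@H]2/C=C(/C)[C@H](OC(C)=O)/C=C/[C@](C)(O)CC(=O)[C@H]12 | intermediate
26 | 8R,10R diol | C=C1C(=O)O[C@@H]2/C=C(/C)[C@H](OC(C)=O)/C=C/[C@](C)(O)C[C@@H](O)[C@H]12 | intermediate
27 | angelic acid, (Z)-2-methylbut-2-enoic acid | C/C=C(/C)C(=O)O | starting material
28 | angelic 2,4,6-trichlorobenzoic anhydride (formed in the flask, not isolated) | C/C=C(/C)C(=O)OC(=O)c1c(Cl)cc(Cl)cc1Cl | intermediate
29 | CNP0181631.1 | C=C1C(=O)O[C@@H]2/C=C(/C)[C@H](OC(C)=O)/C=C/[C@](C)(O)C[C@@H](OC(=O)/C(C)=C\C)[C@H]12 | target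

**Step count and risks**

Total steps: 17. Longest linear sequence: 15 (steps 1, 2 and 5 to 17; steps 3 and 4 make the side fragment).

Most likely to fail, first: step 13. The ten-membered closure may be outrun by dimerisation of the nitrile oxide or by its intermolecular addition to the α-methylene lactone, and the facial selectivity at C10 rests on a conformational model only. The fallback sets out from 11 and comes back at 23; it makes the C8–C9 bond between two molecules and closes the ring at C3–C4 instead. Methanolysis of the silyl ether of 11 (CSA, MeOH) gives the lactone alcohol F1, Dess–Martin oxidation gives the aldehyde F2 and NH2OH·HCl/NaOAc gives the oxime F3. (E)-4-Methylpenta-2,4-dienal F4 is made by Wittig reaction of methacrolein with (triphenylphosphoranylidene)acetaldehyde. Oxidation of F3 with PhI(OAc)2 in the presence of an excess of F4 generates the nitrile oxide F5, which should add to the terminal 1,1-disubstituted alkene of F4 to give the isoxazoline enal F6 together with its C10 epimer F7; the two are separated by chromatography. An intramolecular Nozaki–Hiyama–Kishi reaction of F6 (CrCl2, NiCl2 cat., chiral sulfonamide ligand, DMSO/THF, high dilution) should close the ten-membered ring to the C3 alcohol F8, and acetylation (Ac2O, pyridine, DMAP) gives 23.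

Second: step 15. The new C8 ketone is β,γ-unsaturated, so the exocyclic C11=C13 double bond may migrate into conjugation, the lactone oxygen may be lost from C6 by β-elimination, or liberated ammonia may add to the α-methylene lactone. The fallback sets out from 23 and comes back at 29; it masks the α-methylene group before the ketone is unveiled. Conjugate addition of thiophenol (PhSH, Et3N cat., CH2Cl2, 0 °C) to 23 gives the sulfide F9 (C11 epimers, both usable). Mo(CO)6/B(OH)3 then gives, through the imine F10, the ketone F11, which has no alkene left to migrate. Me4NBH(OAc)3 gives the anti diol F12, and the mixed anhydride 28 gives the angelate F13. Oxidation with one equivalent of mCPBA at −78 °C gives the sulfoxide F14, whose thermal syn-elimination (toluene, 90 °C, CaCO3) restores the α-methylene lactone and gives 29.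

Third: step 5. Enantio- or syn-selectivity may be incomplete with the γ-substituted bromide and the small enal. The fallback sets out from 4 and 8 and comes back at 14. The allylation is run without a chiral ligand with stoichiometric CrCl2 in THF, which should still be syn-selective and gives, through the hydroxy ester 10 and its enantiomer F15, the racemic cis-lactone, that is 11 together with its enantiomer F16. The racemate is taken through step 6 (13 and its enantiomer F17), and the reagent-controlled CBS reduction of step 7 turns the enantiomers into diastereomers, 14 and the lactone-epimeric alcohol F18, which are separated by chromatography.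

Further compounds
F1 | step 13 | (4S,5S)-4-(hydroxymethyl)-5-[(Z)-2-iodoprop-1-enyl]-3-methylideneoxolan-2-one | C=C1C(=O)O[C@H](/C=C(/C)I)[C@@H]1CO
F2 | step 13 | C8 aldehyde of F1 | C=C1C(=O)O[C@H](/C=C(/C)I)[C@@H]1C=O
F3 | step 13 | aldoxime of F2 | C=C1C(=O)O[C@H](/C=C(/C)I)[C@@H]1C=NO
F4 | step 13 | (E)-4-methylpenta-2,4-dienal | C=C(C)/C=C/C=O
F5 | step 13 | nitrile oxide from F3 | C=C1C(=O)O[C@H](/C=C(/C)I)[C@@H]1C#[N+][O-]
F6 | step 13 | isoxazoline enal, C10 configured as in the target | C=C1C(=O)O[C@H](/C=C(/C)I)[C@@H]1C2=NO[C@@](C)(/C=C/C=O)C2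
F7 | step 13 | C10 epimer of F6 | C=C1C(=O)O[C@H](/C=C(/C)I)[C@@H]1C2=NO[C@](C)(/C=C/C=O)C2
F8 | step 13 | macrocyclic isoxazoline with free 3R hydroxyl | C=C1C(=O)O[C@@H]2/C=C(/C)[C@H](O)/C=C/[C@]3(C)ON=C(C3)[C@H]12
F9 | step 15 | thiophenol adduct of 23 (C13 phenylsulfanyl, C11 epimers) | c4ccccc4SCC1C(=O)O[C@@H]2/C=C(/C)[C@H](OC(C)=O)/C=C/[C@]3(C)ON=C(C3)[C@H]12
F10 | step 15 | β-hydroxy imine of the sulfide series | c4ccccc4SCC1C(=O)O[C@@H]2/C=C(/C)[C@H](OC(C)=O)/C=C/[C@](C)(O)CC(=N)[C@H]12
F11 | step 15 | β-hydroxy ketone of the sulfide series | c4ccccc4SCC1C(=O)O[C@@H]2/C=C(/C)[C@H](OC(C)=O)/C=C/[C@](C)(O)CC(=O)[C@H]12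
F12 | step 15 | 8R,10R diol of the sulfide series | c4ccccc4SCC1C(=O)O[C@@H]2/C=C(/C)[C@H](OC(C)=O)/C=C/[C@](C)(O)C[C@@H](O)[C@H]12
F13 | step 15 | C8 angelate of the sulfide series | c4ccccc4SCC1C(=O)O[C@@H]2/C=C(/C)[C@H](OC(C)=O)/C=C/[C@](C)(O)C[C@@H](OC(=O)/C(C)=C\C)[C@H]12
F14 | step 15 | sulfoxide of F13 | O=S(CC1C(=O)O[C@@H]2/C=C(/C)[C@H](OC(C)=O)/C=C/[C@](C)(O)C[C@@H](OC(=O)/C(C)=C\C)[C@H]12)c4ccccc4
F15 | step 5 | enantiomer of 10 | C=C(C(=O)OC)[C@H](CO[Si](C)(C)C(C)(C)C)[C@@H](O)/C=C(/C)I
F16 | step 5 | enantiomer of 11, (4R,5R) | C=C1C(=O)O[C@@H](/C=C(/C)I)[C@H]1CO[Si](C)(C)C(C)(C)C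
F17 | step 5 | enantiomer of 13 | C=C1C(=O)O[C@@H](/C=C(/C)C(=O)C#CC(C)=C)[C@H]1CO[Si](C)(C)C(C)(C)C
F18 | step 5 | diastereomer of 14 (carbinol as in 14, lactone centres inverted) | C=C1C(=O)O[C@@H](/C=C(/C)[C@H](O)C#CC(C)=C)[C@H]1CO[Si](C)(C)C(C)(C)C
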